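**Retrosynthetic overview**
1. Key C–C bond: ring A C3 to the prenyl CH2. Ester 1 is made electrophilic at C3 as its phenyliodonium zwitterion (an enolonium / aryl-cation equivalent) and joined to the nucleophilic allyl carbon of prenylstannane 2 (via 3) to give 4.
2. C–O bond: Ullmann diaryl ether coupling of the unhindered phenol of 4 with bromoaldehyde 5 gives 6.
3. Functional group change: CHO to CH2OH gives the target 7.
4. No ring is formed: both benzene rings are bought intact (ring A in 1, ring B in 5). The prenyl group goes on first, while ring A is still symmetric, and then steers the arylation to the other phenol.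

Assumption: the target has no stereocentre and its only C=C bears two identical methyl groups, so it is achiral and needs no stereocontrol; compounds 1, 2 and 5 are purchased.

**Step 1**
Reactants: 1 methyl 2,6-dihydroxy-4-methylbenzoate; 2 tributyl(3-methylbut-2-en-1-yl)stannane
Product: 4 methyl 2,6-dihydroxy-4-methyl-3-(3-methylbut-2-en-1-yl)benzoate, via phenyliodonium zwitterion 3 (not isolated)
Conditions: PhI(OAc)2 (1.0 equiv), KOH (2 equiv), MeOH, −10 to 0 °C; concentrate; then 2 (1.2 equiv), Pd2(dba)3 (2.5 mol %), AsPh3 (10 mol %), DMF, rt; 1 M HCl work-up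
Reagents that add atoms: (diacetoxyiodo)benzene, CC(=O)OI(OC(C)=O)c1ccccc1 (its PhI unit is held in 3 only and leaves again as iodobenzene)
Why: Proposed new method: PhI(OAc)2/KOH should convert the doubly activated C3–H of the resorcinolate (ortho to one oxygen, para to the other, the enol carbon of a vinylogous β-keto ester) into a C–I(III) bond, giving the ortho-oxido aryl(phenyl)iodonium zwitterion 3 in which the naturally nucleophilic C3 is now electrophilic; Pd(0) then inserts into the ylidic C–I bond with loss of PhI (much faster than insertion into PhI itself at rt), the allylstannane transmetalates, and reductive elimination at the less hindered CH2 terminus gives the linear prenyl arene, so two normally nucleophilic carbons are joined; only one substitution is expected because C3 and C5 of 1 are equivalent and the iodonium group deactivates the ring; the closest known reactions are the formation of 2-(phenyliodonio)phenolates and β-dicarbonyl iodonium ylides with PhI(OAc)2/base, and the Pd-catalysed Stille coupling of phenyliodonium ylides of hydroxyquinones and of diaryliodonium salts with organostannanes; no stereocentre is formed.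

**Step 2**
Reactants: 4 methyl 2,6-dihydroxy-4-methyl-3-(3-methylbut-2-en-1-yl)benzoate; 5 2-bromo-3,5-dimethoxybenzaldehyde
Product: 6 methyl 6-(2-formyl-4,6-dimethoxyphenoxy)-2-hydroxy-4-methyl-3-(3-methylbut-2-en-1-yl)benzoate
Conditions: CuI (10 mol %), picolinic acid (20 mol %), K3PO4 (2 equiv), DMSO, 90 °C, Ar
Reagents that add atoms: none
Why: Ullmann-type Cu(I)/picolinic acid diaryl ether coupling, in which the ortho-formyl group activates the C–Br bond of 5 and the bulky 2,6-disubstituted aryl goes to the C6–OH (free ortho position) rather than the C2–OH wedged between ester and prenyl; ester, aldehyde and alkene tolerate K3PO4/Cu at 90 °C, and no stereocentre is formed.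

**Step 3**
Reactants: 6 methyl 6-(2-formyl-4,6-dimethoxyphenoxy)-2-hydroxy-4-methyl-3-(3-methylbut-2-en-1-yl)benzoate
Product: 7 methyl 2-hydroxy-6-[2-(hydroxymethyl)-4,6-dimethoxyphenoxy]-4-methyl-3-(3-methylbut-2-en-1-yl)benzoate
Conditions: NaBH4, MeOH/THF, 0 °C
Reagents that add atoms: none
Why: Chemoselective borohydride reduction of the aryl aldehyde, which leaves the hydrogen-bonded, di-ortho-substituted methyl ester and the trisubstituted alkene untouched at 0 °C; no stereocentre is formed.

**Compound list**
1 | methyl 2,6-dihydroxy-4-methylbenzoate | COC(=O)c1c(O)cc(C)cc1O | starting material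
2 | tributyl(3-methylbut-2-en-1-yl)stannane | CCCC[Sn](CCCC)(CCCC)CC=C(C)C | starting material
3 | methyl 6-hydroxy-4-methyl-2-oxido-3-(phenyliodonio)benzoate (zwitterion) | COC(=O)c1c(O)cc(C)c([I+]c2ccccc2)c1[O-] | intermediate
4 | methyl 2,6-dihydroxy-4-methyl-3-(3-methylbut-2-en-1-yl)benzoate | COC(=O)c1c(O)cc(C)c(CC=C(C)C)c1O | intermediate
5 | 2-bromo-3,5-dimethoxybenzaldehyde | COc1cc(C=O)c(Br)c(OC)c1 | starting material
6 | methyl 6-(2-formyl-4,6-dimethoxyphenoxy)-2-hydroxy-4-methyl-3-(3-methylbut-2-en-1-yl)benzoate | COC(=O)c1c(Oc2c(C=O)cc(OC)cc2OC)cc(C)c(CC=C(C)C)c1O | intermediate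
7 | methyl 2-hydroxy-6-[2-(hydroxymethyl)-4,6-dimethoxyphenoxy]-4-methyl-3-(3-methylbut-2-en-1-yl)benzoate | COC(=O)c1c(Oc2c(CO)cc(OC)cc2OC)cc(C)c(CC=C(C)C)c1O | target

**Totals**
Total step count: 3. Longest linear sequence: 3 (1 → 4 → 6 → 7).

**Steps most likely to fail, with fallbacks**
Step 1 is the riskiest. PhI(OAc)2 may oxidise the resorcinol instead of forming the C–I(III) bond, or the Pd step may transfer phenyl or give back 1. The fallback sets out from 1 and returns at 4: brominate 1 with NBS (MeCN, 0 °C; C3 and C5 are equivalent) to methyl 3-bromo-2,6-dihydroxy-4-methylbenzoate F1, the isolable α-halo-enol form of the same electrophilic C3 synthon. Then couple F1 with 2 in a Stille reaction (Pd(P-t-Bu3)2, dioxane, 80 °C) to give 4.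

Step 2 is next. The Cu coupling joins a di-ortho-substituted bromide to a hydrogen-bonded phenol and may stall or lose selectivity between the two phenols. The fallback sets out from 4 and returns at 6: make 2-fluoro-3,5-dimethoxybenzaldehyde F2 from 3,5-dimethoxybenzaldehyde with Selectfluor (MeCN). Then join it to 4 by uncatalysed SNAr ortho to the formyl group (K2CO3, DMAc, 110 °C) to give 6.

Step 3 is the least risky. The concern is that the new benzylic alkoxide or borate interferes with the neighbouring salicylate ester (partial ester reduction or lactonisation). The fallback sets out from 5 and returns at 7: reduce 5 first (NaBH4, MeOH, 0 °C) to (2-bromo-3,5-dimethoxyphenyl)methanol F3. Then couple F3 with 4 under the Cu/picolinic acid conditions, which arylate phenols in preference to aliphatic alcohols, to give 7 directly without a late reduction.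

**Further compounds**
F1 | step 1 | methyl 3-bromo-2,6-dihydroxy-4-methylbenzoate | COC(=O)c1c(O)cc(C)c(Br)c1O
F2 | step 2 | 2-fluoro-3,5-dimethoxybenzaldehyde | COc1cc(C=O)c(F)c(OC)c1
F3 | step 3 | (2-bromo-3,5-dimethoxyphenyl)methanol | COc1cc(CO)c(Br)c(OC)c1
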